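**Strategy**

The ten terpenoid carbons are read as a linalool chain C1′–C8′ whose ends C1′ and C8′ both sit on the spiro carbon C6 of the trione, and whose C2′–C6′ bond is shared by the cyclopentane (C2′–C6′) and the spirocyclohexane (C6, C1′, C2′, C6′, C7′, C8′). Disconnecting C2′–C6′ and C6–C1′ gives a dienone, C6=C8′–C7′=C6′, tethered to the C1′=C2′ vinyl group. Condensation of (R)-8-oxolinalool silyl ether with a trione carrying masked prenyl groups forms this dienone, stored in the pot as its 2H-pyran; on heating, one intramolecular Diels–Alder reaction closes both carbocycles and sets C6, C2′ and C6′. The aldehyde and the trione contain neither ring.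

Key step: step 5

Remark on labels: trione ring C1–C6 (C1 = carbonyl between the acetyl-bearing C2 and the spiro carbon; C3 = enol carbon; C4 = gem-disubstituted carbon; C5 = carbonyl between C4 and C6; C6 = spiro carbon). Terpenoid carbons C1′–C8′ follow linalool (C3′ and C7′ carry OH and CH3). Target: (6S,2′S,3′R,6′R,7′R).

Remark on tautomers: the β-triketones are tautomeric mixtures and are written in the enol form of the target.

Remark on the mask: the prenyl groups are carried as a spirocyclopentene because the radical hydration of step 6 could not tell the C7′=C8′ ring olefin from prenyl olefins.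

Remark on supply: (R)-(−)-linalool of high enantiomeric purity is taken as commercial.

**Route**

Step 1
Reactants: 1 2,4,6-trihydroxyacetophenone
Product: 2 2-acetyl-4,4-diallyl-3-hydroxycyclohex-2-ene-1,5-dione
Conditions: allyl bromide (2.2 equiv), KOH (aq.), 0 to 23 °C
Reagents that add atoms: allyl bromide C=CCBr
Why: Alkylative dearomatisation, in which the phloroglucinol anion is C-allylated twice at the same ring carbon (SN2, as in the classical gem-prenylation of acylphloroglucinols), should give the non-aromatic enolised triketone that keeps one acidic ring C–H (the future C6), the 3,5-diallyl isomer being the expected by-product; no stereocenter is formed.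

Step 2
Reactants: 2 2-acetyl-4,4-diallyl-3-hydroxycyclohex-2-ene-1,5-dione
Product: 3 9-acetyl-10-hydroxyspiro[4.5]deca-2,9-diene-6,8-dione
Conditions: second-generation Grubbs catalyst RuCl2(=CHPh)(H2IMes)(PCy3) (3 mol %), CH2Cl2, 40 °C
Reagents that add atoms: none
Why: Ring-closing metathesis of the gem-diallyl group (favoured by the quaternary carbon, driven by loss of ethene) should give the spirocyclopentene, a disubstituted olefin that masks both prenyl groups; no stereocenter is formed.

Step 3
Reactants: 4 (R)-(−)-linalool
Product: 5 (R)-linalool triethylsilyl ether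
Conditions: Et3SiOTf, 2,6-lutidine, CH2Cl2, −78 to 0 °C
Reagents that add atoms: triethylsilyl trifluoromethanesulfonate CC[Si](CC)(CC)OS(=O)(=O)C(F)(F)F
Why: Silyl triflate silylation of the hindered tertiary allylic alcohol leaves the C3′ stereocenter untouched, and the ether later prevents oxa-Michael cyclisation of the C3′ oxygen onto the enal and the dienone.

Step 4
Reactants: 5 (R)-linalool triethylsilyl ether
Product: 6 (2E,6R)-2,6-dimethyl-6-(triethylsilyloxy)octa-2,7-dienal
Conditions: SeO2 (1.5 equiv), 1,4-dioxane, 80 °C
Reagents that add atoms: selenium dioxide O=[Se]=O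
Why: Riley allylic oxidation (ene reaction, then 2,3-sigmatropic shift) should attack the (E)-methyl group at the more substituted end of the trisubstituted olefin and run on to the (E)-enal, while the vinyl group has no allylic hydrogen and the stereocenter is remote.

Step 5
Reactants: 3 9-acetyl-10-hydroxyspiro[4.5]deca-2,9-diene-6,8-dione; 6 (2E,6R)-2,6-dimethyl-6-(triethylsilyloxy)octa-2,7-dienal
Product: 9 (6S,2′S,3′R,6′R)-cycloadduct with C7′=C8′ olefin and C3′ silyl ether, via dienone 7 (not isolated), via pyran 8 (not isolated)
Conditions: ethylenediammonium diacetate (10 mol %), 4 Å sieves, toluene, 23 °C; then dilution with degassed toluene to 0.01 M, 2,6-di-tert-butyl-4-methylphenol (cat.), 130 °C, sealed tube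
Reagents that add atoms: none
Why: Knoevenagel condensation at C6, the only acidic ring C–H of 3, should give the 1-oxatriene 7, which at 23 °C rests as 2H-pyran 8 (oxa-6π electrocyclisation through the C5 oxygen, the one not engaged in the hydrogen-bonded acyl-enol unit; both C6′ epimers, which is of no consequence), and heating reopens 8 to 7, whose C6=C8′–C7′=C6′ diene, made strongly electron-poor by the two carbonyl groups on C6, adds the tethered C1′=C2′ vinyl group in an inverse-electron-demand intramolecular Diels–Alder reaction. The closest known reaction types are the domino Knoevenagel/cycloaddition of alkylidene-1,3-diones that carry a pendant olefin and the thermal intramolecular Diels–Alder reaction of (E)-nona-1,3,8-trienes to hexahydroindenes. The cyclopentane is closed by the tether-side C2′–C6′ bond (five-membered ring through C3′, C4′ and C5′), and the same bond together with C1′–C6 completes the six-membered Diels–Alder ring, both σ-bonds forming in one concerted, asynchronous step. The trans ring fusion (C2′/C6′) should follow from the anti arrangement of the three-atom tether, favoured when the internal bond at the most electrophilic diene carbon C6′ leads; the face of the vinyl group is set by C3′ (silyloxy group in the olefin plane, methyl group roughly anti to the forming bond); C6 is set by the diene geometry, the C5 carbonyl being held on the inside by the reversible C5–O pyran closure and so ending cis to H-6′. The step needs the carbon [4+2] mode to win over reclosure to 8 (reversible and harmless), over hetero-Diels–Alder addition (geometrically out of reach with this tether) and over oxa-Michael addition of the C3′ oxygen (blocked by the silyl ether), and it needs the C6=C8′ geometry to persist, which the low loading of the amine salt and the fast reclosure or cycloaddition of the strained cisoid dienone should secure.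

Step 6
Reactants: 9 (6S,2′S,3′R,6′R)-cycloadduct with C7′=C8′ olefin and C3′ silyl ether
Product: 11 (6S,2′S,3′R,6′R,7′R)-C7′ tertiary alcohol with C3′ silyl ether and spirocyclopentene, via hydroperoxide 10 (not isolated)
Conditions: Co(acac)2 (20 mol %), PhSiH3, O2 (1 atm), i-PrOH/THF, 23 °C; then PPh3
Reagents that add atoms: dioxygen O=O
Why: Mukaiyama hydration, in which a cobalt hydride transfers a hydrogen atom to C8′ of the trisubstituted olefin (the cis-disubstituted cyclopentene is a far poorer acceptor) and O2 should trap the tertiary C7′ radical from the equatorial side, away from the axial C1 carbonyl on C6 and the axial H-2′, so that the new OH is equatorial and trans to C5′ (7′R) with the methyl group axial; PPh3 reduces the hydroperoxide.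

Step 7
Reactants: 11 (6S,2′S,3′R,6′R,7′R)-C7′ tertiary alcohol with C3′ silyl ether and spirocyclopentene
Product: 13 (6S,2′S,3′R,6′R,7′R)-dialdehyde with two 2-oxoethyl groups on C4, via diol 12 (not isolated)
Conditions: OsO4 (2 mol %), NaIO4 (4 equiv), 2,6-lutidine, 1,4-dioxane/H2O, 23 °C
Reagents that add atoms: sodium periodate [Na+].[O-]I(=O)(=O)=O
Why: Lemieux–Johnson oxidation, in which OsO4 dihydroxylates the only C=C bond that is not part of the electron-poor enol and NaIO4 cleaves the cis-diol and reoxidises osmium, should unmask the two 2-oxoethyl arms on C4 without touching a stereocenter.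

Step 8
Reactants: 13 (6S,2′S,3′R,6′R,7′R)-dialdehyde with two 2-oxoethyl groups on C4
Product: 14 C3′ triethylsilyl ether of the target
Conditions: i-PrPPh3I (6 equiv), n-BuLi (6 equiv), THF, 0 °C; then 13, −78 to 23 °C
Reagents that add atoms: isopropyltriphenylphosphonium iodide CC(C)[P+](c1ccccc1)(c1ccccc1)c1ccccc1.[I-]
Why: Twofold Wittig olefination with the non-stabilised isopropylidene ylide should turn each CH2CHO arm into a prenyl group, the excess of ylide allowing for the acidic enol and hydroxyl protons; no stereocenter is formed or epimerisable.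

Step 9
Reactants: 14 C3′ triethylsilyl ether of the target
Product: 15 CNP0266834.1 (target)
Conditions: HF·pyridine, pyridine, THF, 0 to 23 °C
Reagents that add atoms: none
Why: Fluoride-induced desilylation under pyridine-buffered conditions should free the tertiary C3′ alcohol with retention (the C–O bond is not broken) while the prenyl groups and tertiary alcohols are left intact.

**Compound list**

1 | 2,4,6-trihydroxyacetophenone | CC(=O)c1c(O)cc(O)cc1O | starting material
2 | 2-acetyl-4,4-diallyl-3-hydroxycyclohex-2-ene-1,5-dione | CC(=O)C1=C(O)C(CC=C)(CC=C)C(=O)CC1=O | intermediate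
3 | 9-acetyl-10-hydroxyspiro[4.5]deca-2,9-diene-6,8-dione (trione with the prenyl groups masked as a spirocyclopentene) | CC(=O)C1=C(O)C2(CC=CC2)C(=O)CC1=O | intermediate
4 | (R)-(−)-linalool, (3R)-3,7-dimethylocta-1,6-dien-3-ol | CC(C)=CCC[C@@](C)(O)C=C | starting material
5 | (R)-linalool triethylsilyl ether | CC(C)=CCC[C@@](C)(O[Si](CC)(CC)CC)C=C | intermediate
6 | (2E,6R)-2,6-dimethyl-6-(triethylsilyloxy)octa-2,7-dienal | O=C/C(C)=C/CC[C@@](C)(O[Si](CC)(CC)CC)C=C | intermediate
7 | dienone: 3 carrying at C6 the (2E,6R)-2,6-dimethyl-6-(triethylsilyloxy)octa-2,7-dien-1-ylidene group, C5 carbonyl cis to C7′ | CC(=O)C1=C(O)C2(CC=CC2)C(=O)/C(=C\C(C)=C\CC[C@@](C)(O[Si](CC)(CC)CC)C=C)C1=O | intermediate (not isolated)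
8 | 6-acetyl-7-hydroxy-3-methyl-2-[(3R)-3-methyl-3-(triethylsilyloxy)pent-4-en-1-yl]spiro[chromene-8,1′-cyclopent[3]ene]-5(2H)-one (pyran oxygen on C5; both C6′ epimers) | CC(=O)C1=C(O)C2(CC=CC2)C3=C(C=C(C)C(CC[C@@](C)(O[Si](CC)(CC)CC)C=C)O3)C1=O | intermediate (not isolated)
9 | (6S,2′S,3′R,6′R)-cycloadduct: C6 spiro-linked to C1′ and C8′, trans-fused C2′–C6′ bicycle, C7′=C8′ olefin, C3′ silyl ether, spirocyclopentene on C4 | CC(=O)C1=C(O)C4(CC=CC4)C(=O)[C@@]2(C[C@H]3[C@@H](CC[C@@]3(C)O[Si](CC)(CC)CC)C(C)=C2)C1=O | intermediate
10 | (7′R)-C7′ hydroperoxide of 9 | CC(=O)C1=C(O)C4(CC=CC4)C(=O)[C@@]2(C[C@H]3[C@@H](CC[C@@]3(C)O[Si](CC)(CC)CC)[C@](C)(OO)C2)C1=O | intermediate (not isolated)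
11 | (6S,2′S,3′R,6′R,7′R)-C7′ tertiary alcohol with C3′ silyl ether and spirocyclopentene on C4 | CC(=O)C1=C(O)C4(CC=CC4)C(=O)[C@@]2(C[C@H]3[C@@H](CC[C@@]3(C)O[Si](CC)(CC)CC)[C@](C)(O)C2)C1=O | intermediate
12 | cis-cyclopentane-1,2-diol from 11 (either face) | CC(=O)C1=C(O)C4(CC(O)C(O)C4)C(=O)[C@@]2(C[C@H]3[C@@H](CC[C@@]3(C)O[Si](CC)(CC)CC)[C@](C)(O)C2)C1=O | intermediate (not isolated)
13 | (6S,2′S,3′R,6′R,7′R)-dialdehyde with two 2-oxoethyl groups on C4 | CC(=O)C1=C(O)C(CC=O)(CC=O)C(=O)[C@@]2(C[C@H]3[C@@H](CC[C@@]3(C)O[Si](CC)(CC)CC)[C@](C)(O)C2)C1=O | intermediate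
14 | C3′ triethylsilyl ether of the target (6S,2′S,3′R,6′R,7′R) | CC(=O)C1=C(O)C(CC=C(C)C)(CC=C(C)C)C(=O)[C@@]2(C[C@H]3[C@@H](CC[C@@]3(C)O[Si](CC)(CC)CC)[C@](C)(O)C2)C1=O | intermediate
15 | CNP0266834.1, (6S,2′S,3′R,6′R,7′R) | CC(=O)C1=C(O)C(CC=C(C)C)(CC=C(C)C)C(=O)[C@@]2(C[C@H]3[C@@H](CC[C@@]3(C)O)[C@](C)(O)C2)C1=O | target

**Step count and risks**

Total steps: 9. Longest linear sequence: 7 steps (steps 3 to 9 from 4; equally steps 1, 2 and 5 to 9 from 1).

Steps most likely to fail:

Step 5. The ring-opened dienone may reclose and slowly decompose before it adds the unactivated vinyl group. The syn transition state may compete and give cis ring fusion. Isomerisation about C6=C8′, by rotation or by reversible addition of the amine salt, may erode control at C6. Fallback, from 3 and 6 back to 9: the condensation is run alone (ethylenediammonium diacetate, CH2Cl2/MeOH, 23 °C) and pyran 8 is isolated free of the amine salt. Its acyl-enol unit is then converted with BF3·OEt2 (1 equiv) and 2,6-di-tert-butylpyridine (CH2Cl2, 0 °C) into the difluoroboron chelate of pyran 8 F1. The covalently bound Lewis acid lowers the diene LUMO and rigidifies the trione, so the cycloaddition should run at 60–80 °C in the absence of any amine and give the difluoroboron chelate of cycloadduct 9 F2. Cleavage of the chelate (NaOAc, aqueous MeOH, 50 °C) comes back to 9.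

Step 6. Capture of the C7′ radical by O2 may show poor facial selectivity, or the radical may be reduced by hydrogen-atom transfer instead of oxygenated. Fallback, from 9 back to 11: dimethyldioxirane (acetone, −20 °C) should epoxidise the trisubstituted olefin on the exposed face, anti to the axial C1 carbonyl, and give the C7′,C8′-epoxide of cycloadduct 9 F3, in which the C–O bond at C7′ is placed by concerted syn transfer. Hydride opening at the secondary C8′ with LiEt3BH (on the sodium salt of the triketone, THF, −78 to 0 °C) returns to 11; the C5 ketone, which lies between two quaternary carbons, is expected to be spared.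

Step 8. The aldehyde arms may enolise and condense, or their lactol forms may react sluggishly, under the strongly basic ylide. Fallback, from 13 back to 14: Julia–Kocienski olefination with 1-phenyl-5-(propan-2-ylsulfonyl)-1H-tetrazole, KN(SiMe3)2 being added to the mixture of sulfone and 13 at −78 °C so that the sulfonyl carbanion is trapped as it forms (no further compound, F0).

Further compounds
F1 | step 5 | difluoroboron chelate of pyran 8 (boron bridging the acetyl oxygen and the C3 oxygen) | CC1=[O+][B-](F)(F)OC2=C1C(=O)C5=C(OC(CC[C@@](C)(O[Si](CC)(CC)CC)C=C)C(C)=C5)C26CC=CC6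
F2 | step 5 | difluoroboron chelate of cycloadduct 9 | CC1=[O+][B-](F)(F)OC2=C1C(=O)[C@]5(C[C@H]3[C@@H](CC[C@@]3(C)O[Si](CC)(CC)CC)C(C)=C5)C(=O)C26CC=CC6
F3 | step 6 | C7′,C8′-epoxide of cycloadduct 9 (oxygen cis to H-6′) | CC(=O)C1=C(O)C4(CC=CC4)C(=O)[C@@]2(C[C@H]3[C@@H](CC[C@@]3(C)O[Si](CC)(CC)CC)[C@]6(C)O[C@@H]62)C1=O
F0 | step 8 | none | none
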